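**Retrosynthetic overview**
- The plan rests on the tetrahydrofuran ring (O1, C2–C5). C2 bears only H, O1 and the central guaiacyl ring, and its neighbour C3 bears a methyl group beside the C4 methyl. C2 can therefore enter as carbon monoxide, and C3 with its methyl as the vinyl group of a homoallylic alcohol whose carbinol carbon is C5.
- Disconnections, latest first: C9'' methyl from CH2OH; C7''–C8'' by an Evans syn aldol of the aryloxyacetyl imide with veratraldehyde; C2–aryl by arylzinc addition to the C2 oxocarbenium ion of a lactol-derived sulfone; C2–C3 and O1–C2 by hydroxyl-directed branched hydroformylation with lactol closure; C4–C5 by (Z)-crotylboration of veratraldehyde.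
- Only one ring is built, the tetrahydrofuran, and it closes in the hydroformylation step. The three benzene rings are bought.
- Stereocontrol: C4/C5 come from the crotylborane and C3 from equilibration at the lactone stage. C2 comes from attack on the ring face opposite C4-Me and C5-aryl. The ring is 2,3-cis, 3,4-trans, 4,5-cis, so the aryl group, not hydride, must be the incoming group. C7''/C8'' come from the oxazolidinone.

Key step: step 2

Remark on the chemistry: ring atoms are O1, C2 (central aryl), C3, C4, C5 (veratryl) and the side chain is C7'' (carbinol), C8'' (aryloxy carbon), C9'' (methyl); the target reads (2S,3R,4R,5S) and (7''R,8''R) = threo; the hydroformylation is not assumed to control C3, so 10 and 11 are written with C3 undefined, and 13 is the same lactol as 10 as the single (3R) epimer.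

**Step 1**
Reactants: 1 veratraldehyde (3,4-dimethoxybenzaldehyde); 2 cis-2-butene
Product: 6 (1S,2R)-1-(3,4-dimethoxyphenyl)-2-methylbut-3-en-1-ol, via (Z)-crotylpotassium 3 (not isolated), via (Z)-crotyldiisopinocampheylborane 4 (not isolated), via homoallylic diisopinocampheylborinate 5 (not isolated)
Conditions: 2, n-BuLi, KOt-Bu, THF, −78 to −45 °C; (−)-Ipc2BOMe [antipode made from (+)-α-pinene], −78 °C; BF3·OEt2, then 1, −78 °C; NaOH, H2O2, 0 °C to rt
Reagents that add atoms: none
Why: Brown asymmetric crotylboration runs through a closed chair (Zimmerman–Traxler) transition state, so the Z geometry of 4 becomes the syn C1/C2 relationship (later 4,5-cis), and the Ipc ligands derived from (+)-α-pinene direct attack to the Si face of the aldehyde, which should set (1S,2R).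

**Step 2**
Reactants: 6 (1S,2R)-1-(3,4-dimethoxyphenyl)-2-methylbut-3-en-1-ol; 7 carbon monoxide
Product: 10 (4R,5S)-5-(3,4-dimethoxyphenyl)-3,4-dimethyltetrahydrofuran-2-ol (lactol; both anomers; both C3 epimers; the 3R,4R,5S isomer is the one needed), via diphenylphosphinite ester 8 (not isolated), via branched hydroxy aldehyde 9 (not isolated)
Conditions: Rh(acac)(CO)2 (2 mol %), Ph2POMe (10 mol %), 4 Å MS, CO/H2 (1:1, 20 bar), THF, 40 °C
Reagents that add atoms: none
Why: Ph2POMe swaps its methoxy group for the C5–OH of 6 (the sieves take up the methanol), and the phosphorus of the resulting ester 8 binds the rhodium hydride, so hydrometalation of the vinyl group has to pass through a six-membered chelate (Rh, P, O, C5, C4, C3) that leaves rhodium on the internal carbon C3; migratory insertion of CO makes the C2–C3 bond, H2 cleaves the acyl–rhodium bond to give aldehyde 9, and alcohol exchange hands the phosphinite to the next molecule of 6. The closest known reaction type is the branched-selective hydroformylation of homoallylic alcohols with a catalytic, reversibly bound phosphinite directing group, which ends in γ-lactols. The tetrahydrofuran ring closes by 5-exo-trig addition of the C5 hydroxyl to the new formyl carbon (bond O1–C2). C4 and C5 are spectators; the new centre C3 is fixed in the hydrometalation, but the chelate carries the C4 methyl and C5 aryl groups cis to each other and offers no bias that can be relied on, so both C3 epimers are accepted and merged in step 4, and the anomeric centre C2 is an equilibrating mixture that is erased in step 7. The selectivity the step needs is branched over linear (and hydroformylation over alkene isomerisation or hydrogenation), and it is secured by the free secondary hydroxyl in the homoallylic position to an unhindered terminal vinyl group, since without the tether the same catalyst would give mainly the linear aldehyde and a six-membered lactol.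

**Step 3**
Reactants: 10 lactol (C2/C3 mixture)
Product: 11 (4R,5S)-5-(3,4-dimethoxyphenyl)-3,4-dimethyldihydrofuran-2(3H)-one (both C3 epimers)
Conditions: TEMPO (10 mol %), PhI(OAc)2, CH2Cl2, rt
Reagents that add atoms: none
Why: Oxoammonium (TEMPO/PhI(OAc)2) oxidation of a lactol to the γ-lactone removes the anomeric mixture and makes C3 the α-carbon of an ester, while C4, C5 and the electron-rich arene should be untouched by this mild oxidant.

**Step 4**
Reactants: 11 lactone (both C3 epimers)
Product: 12 (3R,4R,5S)-5-(3,4-dimethoxyphenyl)-3,4-dimethyldihydrofuran-2(3H)-one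
Conditions: DBU (1 equiv), toluene, 90 °C; residual 3,4-cis isomer separated and resubmitted
Reagents that add atoms: none
Why: Base-mediated thermodynamic epimerisation through the lactone enolate should funnel both epimers into the isomer with C3-Me trans to C4-Me, because the alternative places C3-Me, C4-Me and the C5 aryl group all on one face, and C4 and C5 carry no acidic hydrogen.

**Step 5**
Reactants: 12 (3R,4R,5S)-lactone
Product: 13 (3R,4R,5S)-5-(3,4-dimethoxyphenyl)-3,4-dimethyltetrahydrofuran-2-ol (anomeric mixture)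
Conditions: i-Bu2AlH, CH2Cl2, −78 °C; aq. KNa tartrate
Reagents that add atoms: none
Why: Partial reduction of a γ-lactone with i-Bu2AlH stops at the aluminium hemiacetal at −78 °C and returns the lactol oxidation level as a single C3 epimer, the cold non-basic medium leaving C3 intact.

**Step 6**
Reactants: 13 (3R,4R,5S)-lactol
Product: 14 (3R,4R,5S)-2-(benzenesulfonyl)-5-(3,4-dimethoxyphenyl)-3,4-dimethyltetrahydrofuran (anomeric mixture)
Conditions: PhSO2H, CaCl2, CH2Cl2, rt
Reagents that add atoms: benzenesulfinic acid, OS(=O)c1ccccc1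
Why: Acid-promoted exchange of a lactol hydroxyl for sulfinate (formation of a 2-sulfonyl cyclic ether through the oxocarbenium ion, S-attack, water taken up by CaCl2) gives a storable oxocarbenium precursor whose anomeric configuration is irrelevant.

**Step 7**
Reactants: 14 2-benzenesulfonyl tetrahydrofuran; 15 1-(benzyloxy)-4-bromo-2-methoxybenzene
Product: 18 (2S,3R,4R,5S)-2-[4-(benzyloxy)-3-methoxyphenyl]-5-(3,4-dimethoxyphenyl)-3,4-dimethyltetrahydrofuran, via arylmagnesium bromide 16 (not isolated), via arylzinc bromide 17 (not isolated)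
Conditions: 15, Mg, THF, rt to 40 °C; ZnBr2, THF, 0 °C to rt; then 14, THF, rt
Reagents that add atoms: none
Why: In this known substitution of 2-sulfonyl cyclic ethers by arylzinc halides the magnesium and zinc bromides ionise the sulfone, and the aryl group should add by inside attack on the envelope (C4 as flap, both methyl groups pseudo-equatorial, C5 aryl pseudo-axial on the other face), that is opposite C4-Me and C5-aryl, which places it cis to C3-Me and trans to the C5 aryl group (2S), whereas hydride attack from that same face on a 2-aryl oxocarbenium ion would give the unwanted 2,5-cis epimer.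

**Step 8**
Reactants: 18 benzyl ether
Product: 19 4-[(2S,3R,4R,5S)-5-(3,4-dimethoxyphenyl)-3,4-dimethyltetrahydrofuran-2-yl]-2-methoxyphenol
Conditions: H2 (1 atm), 10% Pd/C, EtOAc, rt, stopped at consumption of 18
Reagents that add atoms: none
Why: Catalytic hydrogenolysis cleaves the unhindered primary benzyl aryl ether much faster than the two hindered secondary benzylic C–O bonds of the ring, so no stereocentre should be touched.

**Step 9**
Reactants: 19 phenol; 20 bromoacetic acid
Product: 21 2-{4-[(2S,3R,4R,5S)-5-(3,4-dimethoxyphenyl)-3,4-dimethyltetrahydrofuran-2-yl]-2-methoxyphenoxy}acetic acid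
Conditions: NaH (3 equiv), THF–DMF, 0 °C to rt; dilute HCl to pH 3, 0 °C
Reagents that add atoms: none
Why: Williamson ether synthesis of the sodium phenoxide with sodium bromoacetate is a fast SN2 reaction at an α-halo carboxylate, and the basic medium cannot disturb the acid-sensitive ring.

**Step 10**
Reactants: 21 aryloxyacetic acid; 22 (S)-4-benzyloxazolidin-2-one
Product: 24 (S)-4-benzyl-3-(2-{4-[(2S,3R,4R,5S)-5-(3,4-dimethoxyphenyl)-3,4-dimethyltetrahydrofuran-2-yl]-2-methoxyphenoxy}acetyl)oxazolidin-2-one, via mixed pivalic anhydride 23 (not isolated)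
Conditions: PivCl, Et3N, THF, −20 °C; then LiCl, 22, −20 °C to rt
Reagents that add atoms: none
Why: N-acylation of the oxazolidinone through the mixed pivalic anhydride (LiCl/Et3N variant) occurs at the less hindered acyl carbon and avoids strong base and acid chlorides.

**Step 11**
Reactants: 24 aryloxyacetyl imide; 1 veratraldehyde
Product: 27 (S)-4-benzyl-3-[(2S,3R)-3-(3,4-dimethoxyphenyl)-2-{4-[(2S,3R,4R,5S)-5-(3,4-dimethoxyphenyl)-3,4-dimethyltetrahydrofuran-2-yl]-2-methoxyphenoxy}-3-hydroxypropanoyl]oxazolidin-2-one, via (Z)-dibutylboron enolate 25 (not isolated), via dibutylboron aldolate 26 (not isolated)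
Conditions: Bu2BOTf, Et3N, CH2Cl2, −78 to 0 °C; 1, −78 to 0 °C; pH 7 buffer, MeOH, H2O2, 0 °C
Reagents that add atoms: none
Why: In this Evans syn aldol reaction of a glycolate-type imide the (Z)-boron enolate reacts through a dipole-minimised Zimmerman–Traxler chair on the face away from the benzyl group of the (S)-auxiliary, which should set C8'' and C7'' together as the syn (threo) pair that becomes (7''R,8''R).

**Step 12**
Reactants: 27 aldol adduct
Product: 28 (1R,2R)-1-(3,4-dimethoxyphenyl)-2-{4-[(2S,3R,4R,5S)-5-(3,4-dimethoxyphenyl)-3,4-dimethyltetrahydrofuran-2-yl]-2-methoxyphenoxy}propane-1,3-diol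
Conditions: LiBH4, MeOH (1 equiv), Et2O–THF, 0 °C
Reagents that add atoms: none
Why: Reductive removal of the auxiliary with LiBH4 attacks the exocyclic imide carbonyl selectively and gives the primary alcohol C9'' at a temperature at which retro-aldol cleavage and C8'' epimerisation should not compete.

**Step 13**
Reactants: 28 1,3-diol
Product: 29 (2R,3R)-3-(3,4-dimethoxyphenyl)-2-{4-[(2S,3R,4R,5S)-5-(3,4-dimethoxyphenyl)-3,4-dimethyltetrahydrofuran-2-yl]-2-methoxyphenoxy}-3-hydroxypropyl 4-methylbenzenesulfonate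
Conditions: TsCl (1.1 equiv), Et3N, DMAP (cat.), CH2Cl2, 0 °C
Reagents that add atoms: p-toluenesulfonyl chloride, Cc1ccc(S(=O)(=O)Cl)cc1
Why: Chemoselective sulfonylation should take the unhindered primary C9'' hydroxyl in preference to the hindered secondary benzylic C7'' hydroxyl.

**Step 14**
Reactants: 29 primary tosylate
Product: 30 (1R,2R)-1-(3,4-dimethoxyphenyl)-2-{4-[(2S,3R,4R,5S)-5-(3,4-dimethoxyphenyl)-3,4-dimethyltetrahydrofuran-2-yl]-2-methoxyphenoxy}propan-1-ol (target)
Conditions: LiEt3BH (excess), THF, 0 °C to rt; then H2O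
Reagents that add atoms: none
Why: SN2 displacement of a primary tosylate by the very nucleophilic triethylborohydride turns C9'' into the methyl group without touching a stereocentre, the C7'' alkoxide being tied up as its triethylborane complex.

**Compound list**
1 | veratraldehyde (3,4-dimethoxybenzaldehyde) | COc1ccc(C=O)cc1OC | starting material
2 | cis-2-butene | C/C=C\C | starting material
3 | (Z)-crotylpotassium | C/C=C\C[K] | intermediate
4 | (Z)-crotyldiisopinocampheylborane, Ipc groups from (+)-α-pinene | C/C=C\CB([C@@H]1C[C@@H]2C[C@H]([C@H]1C)C2(C)C)[C@@H]1C[C@@H]2C[C@H]([C@H]1C)C2(C)C | intermediate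
5 | (1S,2R)-1-(3,4-dimethoxyphenyl)-2-methylbut-3-en-1-yl diisopinocampheylborinate | C[C@@H]1[C@H]2C[C@H](C2(C)C)C[C@H]1B(O[C@H](c1ccc(OC)c(OC)c1)[C@H](C)C=C)[C@@H]1C[C@@H]2C[C@H]([C@H]1C)C2(C)C | intermediate
6 | (1S,2R)-1-(3,4-dimethoxyphenyl)-2-methylbut-3-en-1-ol | O[C@H](c1ccc(OC)c(OC)c1)[C@H](C)C=C | intermediate
7 | carbon monoxide | [C-]#[O+] | starting material
8 | (1S,2R)-1-(3,4-dimethoxyphenyl)-2-methylbut-3-en-1-yl diphenylphosphinite | c1ccccc1P(c1ccccc1)O[C@H](c1ccc(OC)c(OC)c1)[C@H](C)C=C | intermediate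
9 | (3R,4S)-4-(3,4-dimethoxyphenyl)-4-hydroxy-2,3-dimethylbutanal (both C2 epimers) | O[C@H](c1ccc(OC)c(OC)c1)[C@H](C)C(C)C=O | intermediate
10 | (4R,5S)-5-(3,4-dimethoxyphenyl)-3,4-dimethyltetrahydrofuran-2-ol (both anomers, both C3 epimers) | OC1O[C@H](c2ccc(OC)c(OC)c2)[C@H](C)C1C | intermediate
11 | (4R,5S)-5-(3,4-dimethoxyphenyl)-3,4-dimethyldihydrofuran-2(3H)-one (both C3 epimers) | O=C1O[C@H](c2ccc(OC)c(OC)c2)[C@H](C)C1C | intermediate
12 | (3R,4R,5S)-5-(3,4-dimethoxyphenyl)-3,4-dimethyldihydrofuran-2(3H)-one | O=C1O[C@H](c2ccc(OC)c(OC)c2)[C@H](C)[C@H]1C | intermediate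
13 | (3R,4R,5S)-5-(3,4-dimethoxyphenyl)-3,4-dimethyltetrahydrofuran-2-ol (anomeric mixture) | OC1O[C@H](c2ccc(OC)c(OC)c2)[C@H](C)[C@H]1C | intermediate
14 | (3R,4R,5S)-2-(benzenesulfonyl)-5-(3,4-dimethoxyphenyl)-3,4-dimethyltetrahydrofuran (anomeric mixture) | O=S(=O)(c1ccccc1)C1O[C@H](c2ccc(OC)c(OC)c2)[C@H](C)[C@H]1C | intermediate
15 | 1-(benzyloxy)-4-bromo-2-methoxybenzene | COc1cc(Br)ccc1OCc1ccccc1 | starting material
16 | [4-(benzyloxy)-3-methoxyphenyl]magnesium bromide | COc1cc([Mg]Br)ccc1OCc1ccccc1 | intermediate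
17 | [4-(benzyloxy)-3-methoxyphenyl]zinc bromide | COc1cc([Zn]Br)ccc1OCc1ccccc1 | intermediate
18 | (2S,3R,4R,5S)-2-[4-(benzyloxy)-3-methoxyphenyl]-5-(3,4-dimethoxyphenyl)-3,4-dimethyltetrahydrofuran | COc1cc([C@H]2O[C@H](c3ccc(OC)c(OC)c3)[C@H](C)[C@H]2C)ccc1OCc1ccccc1 | intermediate
19 | 4-[(2S,3R,4R,5S)-5-(3,4-dimethoxyphenyl)-3,4-dimethyltetrahydrofuran-2-yl]-2-methoxyphenol | COc1cc([C@H]2O[C@H](c3ccc(OC)c(OC)c3)[C@H](C)[C@H]2C)ccc1O | intermediate
20 | bromoacetic acid | OC(=O)CBr | starting material
21 | 2-{4-[(2S,3R,4R,5S)-5-(3,4-dimethoxyphenyl)-3,4-dimethyltetrahydrofuran-2-yl]-2-methoxyphenoxy}acetic acid | COc1cc([C@H]2O[C@H](c3ccc(OC)c(OC)c3)[C@H](C)[C@H]2C)ccc1OCC(=O)O | intermediate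
22 | (S)-4-benzyloxazolidin-2-one | O=C1N[C@@H](Cc2ccccc2)CO1 | starting material
23 | mixed anhydride of 21 with pivalic acid | COc1cc([C@H]2O[C@H](c3ccc(OC)c(OC)c3)[C@H](C)[C@H]2C)ccc1OCC(=O)OC(=O)C(C)(C)C | intermediate
24 | (S)-4-benzyl-3-(2-{4-[(2S,3R,4R,5S)-5-(3,4-dimethoxyphenyl)-3,4-dimethyltetrahydrofuran-2-yl]-2-methoxyphenoxy}acetyl)oxazolidin-2-one | COc1cc([C@H]2O[C@H](c3ccc(OC)c(OC)c3)[C@H](C)[C@H]2C)ccc1OCC(=O)N1[C@@H](Cc2ccccc2)COC1=O | intermediate
25 | (Z)-dibutylboron enolate of 24 (aryloxy and boryloxy groups cis) | COc1cc([C@H]2O[C@H](c3ccc(OC)c(OC)c3)[C@H](C)[C@H]2C)ccc1O/C=C(\OB(CCCC)CCCC)N1[C@@H](Cc2ccccc2)COC1=O | intermediate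
26 | dibutylboron aldolate (O-dibutylboryl derivative of 27) | COc1ccc([C@@H](OB(CCCC)CCCC)[C@@H](C(=O)N2[C@@H](Cc3ccccc3)COC2=O)Oc2ccc([C@H]3O[C@H](c4ccc(OC)c(OC)c4)[C@H](C)[C@H]3C)cc2OC)cc1OC | intermediate
27 | (S)-4-benzyl-3-[(2S,3R)-3-(3,4-dimethoxyphenyl)-2-{4-[(2S,3R,4R,5S)-5-(3,4-dimethoxyphenyl)-3,4-dimethyltetrahydrofuran-2-yl]-2-methoxyphenoxy}-3-hydroxypropanoyl]oxazolidin-2-one | COc1ccc([C@@H](O)[C@@H](C(=O)N2[C@@H](Cc3ccccc3)COC2=O)Oc2ccc([C@H]3O[C@H](c4ccc(OC)c(OC)c4)[C@H](C)[C@H]3C)cc2OC)cc1OC | intermediate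
28 | (1R,2R)-1-(3,4-dimethoxyphenyl)-2-{4-[(2S,3R,4R,5S)-5-(3,4-dimethoxyphenyl)-3,4-dimethyltetrahydrofuran-2-yl]-2-methoxyphenoxy}propane-1,3-diol | COc1ccc([C@@H](O)[C@@H](CO)Oc2ccc([C@H]3O[C@H](c4ccc(OC)c(OC)c4)[C@H](C)[C@H]3C)cc2OC)cc1OC | intermediate
29 | (2R,3R)-3-(3,4-dimethoxyphenyl)-2-{4-[(2S,3R,4R,5S)-5-(3,4-dimethoxyphenyl)-3,4-dimethyltetrahydrofuran-2-yl]-2-methoxyphenoxy}-3-hydroxypropyl 4-methylbenzenesulfonate | COc1ccc([C@@H](O)[C@@H](COS(=O)(=O)c2ccc(C)cc2)Oc2ccc([C@H]3O[C@H](c4ccc(OC)c(OC)c4)[C@H](C)[C@H]3C)cc2OC)cc1OC | intermediate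
30 | (1R,2R)-1-(3,4-dimethoxyphenyl)-2-{4-[(2S,3R,4R,5S)-5-(3,4-dimethoxyphenyl)-3,4-dimethyltetrahydrofuran-2-yl]-2-methoxyphenoxy}propan-1-ol (CNP0286615.1) | COc1ccc([C@@H](O)[C@@H](C)Oc2ccc([C@H]3O[C@H](c4ccc(OC)c(OC)c4)[C@H](C)[C@H]3C)cc2OC)cc1OC | target

**Step count**
- Total step count: 14.
- Longest linear sequence: 14 steps (1 and 2 to 30). Compounds 7, 15, 20 and 22 enter as purchased compounds.

**Steps most likely to fail**

**Step 2.**
- What may go wrong: exchange of the hindered, benzylic secondary hydroxyl onto phosphorus may be too slow, or the benzylic phosphinite may rearrange to a phosphine oxide. Undirected linear hydroformylation, alkene isomerisation or hydrogenation would then take over.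
- Fallback: it sets out from 6 and comes back at 12.
  - Hydroboration of the vinyl group with 9-BBN, then NaOH/H2O2, should give (1S,2R)-1-(3,4-dimethoxyphenyl)-2-methylbutane-1,4-diol F1.
  - TEMPO/PhI(OAc)2 oxidises the primary alcohol selectively. The lactol so formed is oxidised on to (4R,5S)-5-(3,4-dimethoxyphenyl)-4-methyldihydrofuran-2(3H)-one F2.
  - Enolisation with LiN(SiMe3)2 in THF at −78 °C and methylation with MeI on the face opposite C4-Me and C5-aryl should give lactone 12.
  - In this variant C2 is the former terminal vinyl carbon and the C3 methyl comes from MeI.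

**Step 11.**
- What may go wrong: Bu2BOTf may bind to O1 and open a benzylic C–O bond of the ring, which would epimerise C2 or C5 towards the more stable trans arrangement. Enolisation of the bulky, polyether-rich imide may also be incomplete, with erosion of facial selectivity.
- Fallback: it sets out from 19 and comes back at 30 without any Lewis acid and with C9'' present as methyl from the start.
  - Mitsunobu reaction of 19 with ethyl (S)-lactate (PPh3, DIAD, THF, 0 °C) should give, with inversion, the ethyl (R)-2-aryloxypropanoate F3.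
  - MeNHOMe·HCl with i-PrMgCl converts it into the Weinreb amide F4.
  - Purchased 3,4-dimethoxyphenylmagnesium bromide gives the (R)-α-aryloxy ketone F5.
  - Reduction with a borohydride that has a non-chelating counter-ion (Bu4NBH4, CH2Cl2–MeOH, −78 °C) should follow the polar Felkin–Anh model and give the threo alcohol 30.

**Step 14.**
- What may go wrong: the C7'' alkoxide formed first may displace the neighbouring tosylate (oxetane closure) in competition with hydride delivery.
- Fallback: it sets out from 29 and comes back at 30 with the internal nucleophile masked.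
  - t-BuMe2SiOTf with 2,6-lutidine in CH2Cl2 at −78 °C should give the silyl ether tosylate F6.
  - LiEt3BH in THF reduces it to the silyl ether of the target F7.
  - Bu4NF in THF releases 30.

**Further compounds**
F1 | step 2 | (1S,2R)-1-(3,4-dimethoxyphenyl)-2-methylbutane-1,4-diol | O[C@H](c1ccc(OC)c(OC)c1)[C@H](C)CCO
F2 | step 2 | (4R,5S)-5-(3,4-dimethoxyphenyl)-4-methyldihydrofuran-2(3H)-one | O=C1O[C@H](c2ccc(OC)c(OC)c2)[C@H](C)C1
F3 | step 11 | ethyl (R)-2-{4-[(2S,3R,4R,5S)-5-(3,4-dimethoxyphenyl)-3,4-dimethyltetrahydrofuran-2-yl]-2-methoxyphenoxy}propanoate | CCOC(=O)[C@@H](C)Oc1ccc([C@H]2O[C@H](c3ccc(OC)c(OC)c3)[C@H](C)[C@H]2C)cc1OC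
F4 | step 11 | (R)-2-{4-[(2S,3R,4R,5S)-5-(3,4-dimethoxyphenyl)-3,4-dimethyltetrahydrofuran-2-yl]-2-methoxyphenoxy}-N-methoxy-N-methylpropanamide | CON(C)C(=O)[C@@H](C)Oc1ccc([C@H]2O[C@H](c3ccc(OC)c(OC)c3)[C@H](C)[C@H]2C)cc1OC
F5 | step 11 | (R)-1-(3,4-dimethoxyphenyl)-2-{4-[(2S,3R,4R,5S)-5-(3,4-dimethoxyphenyl)-3,4-dimethyltetrahydrofuran-2-yl]-2-methoxyphenoxy}propan-1-one | COc1ccc(C(=O)[C@@H](C)Oc2ccc([C@H]3O[C@H](c4ccc(OC)c(OC)c4)[C@H](C)[C@H]3C)cc2OC)cc1OC
F6 | step 14 | (2R,3R)-3-[(tert-butyldimethylsilyl)oxy]-3-(3,4-dimethoxyphenyl)-2-{4-[(2S,3R,4R,5S)-5-(3,4-dimethoxyphenyl)-3,4-dimethyltetrahydrofuran-2-yl]-2-methoxyphenoxy}propyl 4-methylbenzenesulfonate | COc1ccc([C@@H](O[Si](C)(C)C(C)(C)C)[C@@H](COS(=O)(=O)c2ccc(C)cc2)Oc2ccc([C@H]3O[C@H](c4ccc(OC)c(OC)c4)[C@H](C)[C@H]3C)cc2OC)cc1OC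
F7 | step 14 | tert-butyl[(1R,2R)-1-(3,4-dimethoxyphenyl)-2-{4-[(2S,3R,4R,5S)-5-(3,4-dimethoxyphenyl)-3,4-dimethyltetrahydrofuran-2-yl]-2-methoxyphenoxy}propoxy]dimethylsilane | COc1ccc([C@@H](O[Si](C)(C)C(C)(C)C)[C@@H](C)Oc2ccc([C@H]3O[C@H](c4ccc(OC)c(OC)c4)[C@H](C)[C@H]3C)cc2OC)cc1OC
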